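**Retrosynthetic overview**

- The isovanillate ester C–O bond is cut last. Before it, the 2,3-epoxide comes from a 2-methylcyclopentene by hydroxyl-directed epoxidation, and the 2-methyl group from an enol triflate.
- The strategy rests on one feature of the seven-membered ring: the ester carbinol C7 and the tertiary carbinol C5 are separated only by C6H2 (a cis-1,3-diol). This is what remains when a C7 aldehyde adds to the terminal carbon of a methallyl group in a type-two carbonyl-ene closure, giving a 3-methylenecycloheptanol. The exocyclic methylene then becomes C5(OH)CH3 by directed epoxidation and hydride opening.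
- The ene precursor is a trans-3,4-disubstituted cyclopentenyl triflate. The methallyl group arrives by anti conjugate addition to a 4-substituted cyclopentenone, with O-triflation of the resulting enolate.
- The isopropyl-bearing carbon C8 is fixed before the key step. A later correction through a C7 ketone is not relied on, because base would move the β,γ-alkene into conjugation. The side chain is delivered cis from the oxygen of (S)-4-hydroxycyclopentenone by Ueno–Stork cyclisation with isopropyl exo, and that oxygen then leaves by β-elimination to unveil the enone.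
- Ring order: cyclopentane (chiral pool), a temporary fused acetal/lactone that is opened again, the seven-membered ring (ene), then the epoxide.

Key step: step 9

Numbering used in names (azulene): C1 (CH2), C2, C3, C3a, C4, C5, C6, C7, C8, C8a. C7 is the carbinol, C8 carries isopropyl, C5 the tertiary carbinol. In the target, H-3a and H-8a are trans, and the 8-isopropyl, 7-oxygen, 5-hydroxyl and epoxide oxygen all lie on the face of H-8a.

Remark (assumption): the (S)-enantiomer of 4-hydroxycyclopent-2-en-1-one is taken as commercial, as its (R)-enantiomer is. Compounds 2, 4 and 5 are carried as mixtures at centres that are destroyed later (enol ether geometry, acetal carbon, bromine-bearing carbon).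

**Route**

Step 1
Reactants: 1 1,1-diethoxy-3-methylbutane
Product: 2 1-ethoxy-3-methylbut-1-ene (E/Z mixture)
Conditions: TMSOTf, i-Pr2NEt, CH2Cl2, −20 °C → rt
Reagents that add atoms: none
Why: silyl triflate ionises the acetal to an oxocarbenium ion that the hindered amine deprotonates (acetal-to-enol-ether elimination), and no stereocentre is involved.

Step 2
Reactants: 3 (S)-4-hydroxycyclopent-2-en-1-one; 2 1-ethoxy-3-methylbut-1-ene
Product: 4 (4S)-4-[(2-bromo-1-ethoxy-3-methylbutyl)oxy]cyclopent-2-en-1-one (mixture at the acetal and bromine-bearing carbons)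
Conditions: NBS, CH2Cl2, −40 → 0 °C
Reagents that add atoms: N-bromosuccinimide, O=C1CCC(=O)N1Br
Why: bromoacetalisation: NBS brominates the electron-rich enol ether and the α-bromo oxocarbenium ion is captured by the allylic hydroxyl, while the electron-poor enone alkene and the ring stereocentre are untouched.

Step 3
Reactants: 4 mixed bromoacetal
Product: 5 cis-fused keto acetal, 2-ethoxy-3-isopropylhexahydrocyclopenta[b]furan-5-one (ring-fusion hydrogens cis, isopropyl exo and cis to them, acetal epimers)
Conditions: Bu3SnH (slow addition), AIBN (cat.), PhH, 80 °C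
Reagents that add atoms: none
Why: Ueno–Stork radical cyclisation: the nucleophilic secondary alkyl radical adds 5-exo to the enone β-carbon on the face of the tethering oxygen, which fixes the ring-fusion carbon cis to that oxygen, and the isopropyl group should take the convex (exo) side to avoid the cyclopentanone ring, which sets the future C8.

Step 4
Reactants: 5 keto acetal
Product: 6 cis-fused keto lactone, 3-isopropyltetrahydrocyclopenta[b]furan-2,5-dione (isopropyl exo)
Conditions: CrO3, H2SO4, H2O, acetone, 0 °C
Reagents that add atoms: water, O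
Why: Jones oxidation of a 2-alkoxytetrahydrofuran: aqueous acid hydrolyses the acetal to the lactol and chromic acid oxidises it to the γ-lactone, with the three stereocentres unaffected at 0 °C.

Step 5
Reactants: 6 keto lactone
Product: 8 methyl (2S)-3-methyl-2-[(1R)-4-oxocyclopent-2-en-1-yl]butanoate, via enone acid 7 (not isolated)
Conditions: DBU (1.05 equiv), MeCN, 0 °C; then MeI, rt
Reagents that add atoms: iodomethane, CI
Why: E1cB elimination of the β-acyloxy ketone expels the lactone carboxylate and unveils the 4-substituted cyclopentenone, the carboxylate is then alkylated by MeI, and the isopropyl-bearing carbon, α to a carboxylate, is not enolised by the amidine.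

Step 6
Reactants: 8 enone ester
Product: 10 methyl (2S)-3-methyl-2-[(1R,2S)-2-(2-methylprop-2-en-1-yl)-4-(trifluoromethylsulfonyloxy)cyclopent-3-en-1-yl]butanoate, via trimethylsilyl enol ether 9 (not isolated)
Conditions: methallylMgCl, CuBr·SMe2, LiCl, TMSCl, THF, −78 °C; then CsF, PhNTf2, DME, rt
Reagents that add atoms: methallylmagnesium chloride, C=C(C)C[Mg]Cl; N-phenylbis(trifluoromethanesulfonimide), O=S(=O)(N(c1ccccc1)S(=O)(=O)C(F)(F)F)C(F)(F)F; chlorotrimethylsilane (silyl group of 9 only), C[Si](C)(C)Cl
Why: TMSCl-accelerated conjugate addition of the allylic copper reagent occurs anti to the bulky C4 side chain and gives the trans ring substituents and a regiodefined silyl enol ether, which fluoride converts into the enolate that PhNTf2 O-sulfonylates without touching the ester.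

Step 7
Reactants: 10 triflate ester
Product: 11 (2S)-3-methyl-2-[(1R,2S)-2-(2-methylprop-2-en-1-yl)-4-(trifluoromethylsulfonyloxy)cyclopent-3-en-1-yl]butan-1-ol
Conditions: i-Bu2AlH, CH2Cl2, −78 → 0 °C
Reagents that add atoms: none
Why: hydride reduction of the ester to the primary alcohol, with the enol triflate and the alkenes inert at low temperature and no stereocentre affected.

Step 8
Reactants: 11 primary alcohol
Product: 12 (2S)-3-methyl-2-[(1R,2S)-2-(2-methylprop-2-en-1-yl)-4-(trifluoromethylsulfonyloxy)cyclopent-3-en-1-yl]butanal
Conditions: Dess–Martin periodinane, NaHCO3, CH2Cl2, 0 °C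
Reagents that add atoms: none
Why: buffered Dess–Martin oxidation gives the α-branched aldehyde without epimerising its α-carbon, and the aldehyde is used at once.

Step 9
Reactants: 12 aldehyde
Product: 13 7-hydroxy-8-isopropyl-5-methylene-1,3a,4,5,6,7,8,8a-octahydroazulen-2-yl trifluoromethanesulfonate (H-3a/H-8a trans; 8-isopropyl and 7-OH both cis to H-8a)
Conditions: Me2AlCl (2 equiv), CH2Cl2, −78 → −20 °C
Reagents that add atoms: none
Why: Me2AlCl binds the aldehyde oxygen, the carbonyl carbon bonds to the terminal CH2 of the methallyl group while a hydrogen of its methyl group passes to oxygen in a six-centre ene transition state, and the former methyl becomes the exocyclic methylene; this is the known Me2AlCl-promoted type-two carbonyl-ene cyclisation that gives 3-methylenecyclohexanols and 3-methylenecycloheptanols. The seven-membered ring closes in the type-two mode (tether on the central carbon of the ene unit, formally 7-endo with respect to the alkene), templated by the trans substituents on the cyclopentene. The one new stereocentre, C7, is controlled by the adjacent C8: the oxygen has to sit over the hydrogen-donating methyl group (pseudo-axial), and in the chair-like ring the isopropyl group lies anti to the forming C6–C7 bond (pseudo-equatorial), which places hydroxyl and isopropyl cis. The step needs the aldehyde to choose the methallyl alkene over the ring alkene, and the electron-poor enol triflate secures this because it cannot act as ene or Prins partner; excess Me2AlCl scavenges protons, so the aldehyde α-carbon should not epimerise.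

Step 10
Reactants: 13 enol triflate alcohol
Product: 14 8-isopropyl-2-methyl-5-methylene-1,3a,4,5,6,7,8,8a-octahydroazulen-7-ol
Conditions: MeMgBr (3 equiv), Fe(acac)3 (cat.), THF/NMP, −30 → 0 °C
Reagents that add atoms: methylmagnesium bromide, C[Mg]Br
Why: iron-catalysed Kumada-type cross-coupling of the alkenyl triflate with MeMgBr installs the 2-methyl group, the hydroxyl being carried as its magnesium alkoxide and no stereocentre being touched.

Step 11
Reactants: 14 dienol
Product: 15 spiro-epoxy alcohol, 8-isopropyl-2-methyl-1,3a,4,6,7,8,8a-heptahydrospiro[azulene-5,2'-oxiran]-7-ol (epoxide oxygen cis to 7-OH)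
Conditions: VO(acac)2 (cat.), t-BuOOH (1.1 equiv), CH2Cl2, 0 °C → rt
Reagents that add atoms: tert-butyl hydroperoxide, CC(C)(C)OO
Why: hydroxyl-directed epoxidation of a homoallylic alcohol: the vanadate ester of the pseudo-axial 7-hydroxyl delivers oxygen to the near face of the exocyclic methylene, so the new C5–O bond is cis to the hydroxyl, while the remote, undirected cyclopentene reacts far more slowly.

Step 12
Reactants: 15 spiro-epoxy alcohol
Product: 16 8-isopropyl-2,5-dimethyl-1,3a,4,5,6,7,8,8a-octahydroazulene-5,7-diol (cis-1,3-diol)
Conditions: LiAlH4, THF, 0 °C → rt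
Reagents that add atoms: none
Why: hydride opens the 1,1-disubstituted epoxide by SN2 attack at its CH2 terminus, which leaves the C5–O bond and hence the tertiary carbinol configuration untouched and turns the CH2 into the 5-methyl group.

Step 13
Reactants: 16 diol
Product: 17 2,3-epoxy-8-isopropyl-2,5-dimethyldecahydroazulene-5,7-diol (epoxide oxygen on the face of the two hydroxyls and of H-8a)
Conditions: VO(acac)2 (cat.), t-BuOOH, PhMe, rt
Reagents that add atoms: tert-butyl hydroperoxide, CC(C)(C)OO
Why: hydroxyl-directed epoxidation of a bishomoallylic alcohol: both hydroxyls lie on the face anti to H-3a and the tertiary 5-hydroxyl should deliver oxygen to C3=C2 from that face, and the resulting syn epoxy alcohol cannot open transannularly because backside attack is geometrically excluded.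

Step 14
Reactants: 18 isovanillic acid
Product: 20 3-(tert-butyldimethylsilyloxy)-4-methoxybenzoic acid, via bis-silylated isovanillic acid 19 (not isolated)
Conditions: TBSCl (2.2 equiv), imidazole, DMF, rt; then AcOH, THF/H2O, rt
Reagents that add atoms: tert-butyldimethylsilyl chloride, CC(C)(C)[Si](C)(C)Cl
Why: exhaustive silylation followed by selective hydrolysis of the labile silyl ester leaves the aryl silyl ether in place.

Step 15
Reactants: 17 epoxy diol; 20 3-(tert-butyldimethylsilyloxy)-4-methoxybenzoic acid
Product: 22 7-O-[3-(tert-butyldimethylsilyloxy)-4-methoxybenzoyl] derivative of 17, via aroyl chloride 21 (not isolated)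
Conditions: 20, (COCl)2, DMF (cat.), CH2Cl2, 0 °C → rt, concentrate; then 17, DMAP, Et3N, CH2Cl2, rt → 40 °C
Reagents that add atoms: oxalyl chloride (chlorine of 21 only), O=C(Cl)C(=O)Cl
Why: DMAP-catalysed O-acylation by the acid chloride reaches only the secondary 7-hydroxyl, the tertiary hydroxyl being inert, with retention at C7 and basic conditions that spare the epoxide.

Step 16
Reactants: 22 silyl-protected ester
Product: 23 CNP0106636.1 (target)
Conditions: Bu4NF, AcOH, THF, 0 °C
Reagents that add atoms: none
Why: fluoride cleaves the aryl silyl ether, and buffering with acetic acid protects the benzoate ester and the epoxide from the phenoxide and from basic fluoride.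

**Compound list**

1 | 1,1-diethoxy-3-methylbutane | CCOC(CC(C)C)OCC | starting material
2 | 1-ethoxy-3-methylbut-1-ene (E/Z mixture) | CCOC=CC(C)C | intermediate
3 | (S)-4-hydroxycyclopent-2-en-1-one | O=C1C=C[C@@H](O)C1 | starting material
4 | (4S)-4-[(2-bromo-1-ethoxy-3-methylbutyl)oxy]cyclopent-2-en-1-one (diastereomer mixture) | O=C1C=C[C@@H](OC(OCC)C(Br)C(C)C)C1 | intermediate
5 | cis-fused keto acetal, 2-ethoxy-3-isopropylhexahydrocyclopenta[b]furan-5-one, isopropyl exo | CCOC1O[C@H]2CC(=O)C[C@H]2[C@@H]1C(C)C | intermediate
6 | cis-fused keto lactone, 3-isopropyltetrahydrocyclopenta[b]furan-2,5-dione, isopropyl exo | O=C1O[C@H]2CC(=O)C[C@H]2[C@@H]1C(C)C | intermediate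
7 | (2S)-3-methyl-2-[(1R)-4-oxocyclopent-2-en-1-yl]butanoic acid | O=C1C=C[C@@H](C1)[C@@H](C(=O)O)C(C)C | intermediate
8 | methyl (2S)-3-methyl-2-[(1R)-4-oxocyclopent-2-en-1-yl]butanoate | O=C1C=C[C@@H](C1)[C@@H](C(=O)OC)C(C)C | intermediate
9 | trimethylsilyl enol ether of the methallyl adduct | C=C(C)C[C@@H]1C=C(O[Si](C)(C)C)C[C@H]1[C@@H](C(=O)OC)C(C)C | intermediate
10 | methyl (2S)-3-methyl-2-[(1R,2S)-2-(2-methylprop-2-en-1-yl)-4-(trifluoromethylsulfonyloxy)cyclopent-3-en-1-yl]butanoate | C=C(C)C[C@@H]1C=C(OS(=O)(=O)C(F)(F)F)C[C@H]1[C@@H](C(=O)OC)C(C)C | intermediate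
11 | (2S)-3-methyl-2-[(1R,2S)-2-(2-methylprop-2-en-1-yl)-4-(trifluoromethylsulfonyloxy)cyclopent-3-en-1-yl]butan-1-ol | C=C(C)C[C@@H]1C=C(OS(=O)(=O)C(F)(F)F)C[C@H]1[C@@H](CO)C(C)C | intermediate
12 | (2S)-3-methyl-2-[(1R,2S)-2-(2-methylprop-2-en-1-yl)-4-(trifluoromethylsulfonyloxy)cyclopent-3-en-1-yl]butanal | C=C(C)C[C@@H]1C=C(OS(=O)(=O)C(F)(F)F)C[C@H]1[C@@H](C=O)C(C)C | intermediate
13 | 7-hydroxy-8-isopropyl-5-methylene-1,3a,4,5,6,7,8,8a-octahydroazulen-2-yl triflate | O[C@@H]1CC(=C)C[C@H]2[C@@H](CC(OS(=O)(=O)C(F)(F)F)=C2)[C@@H]1C(C)C | intermediate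
14 | 8-isopropyl-2-methyl-5-methylene-1,3a,4,5,6,7,8,8a-octahydroazulen-7-ol | O[C@@H]1CC(=C)C[C@H]2[C@@H](CC(C)=C2)[C@@H]1C(C)C | intermediate
15 | spiro-epoxy alcohol (epoxide oxygen cis to 7-OH) | O[C@@H]1C[C@@]3(CO3)C[C@H]2[C@@H](CC(C)=C2)[C@@H]1C(C)C | intermediate
16 | 8-isopropyl-2,5-dimethyl-1,3a,4,5,6,7,8,8a-octahydroazulene-5,7-diol (cis-diol) | O[C@@H]1C[C@](C)(O)C[C@H]2[C@@H](CC(C)=C2)[C@@H]1C(C)C | intermediate
17 | 2,3-epoxy-8-isopropyl-2,5-dimethyldecahydroazulene-5,7-diol | O[C@@H]1C[C@](C)(O)C[C@H]2[C@@H](C[C@@]3(C)O[C@@H]23)[C@@H]1C(C)C | intermediate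
18 | isovanillic acid | COc1ccc(C(=O)O)cc1O | starting material
19 | tert-butyldimethylsilyl 3-(tert-butyldimethylsilyloxy)-4-methoxybenzoate | COc1ccc(C(=O)O[Si](C)(C)C(C)(C)C)cc1O[Si](C)(C)C(C)(C)C | intermediate
20 | 3-(tert-butyldimethylsilyloxy)-4-methoxybenzoic acid | COc1ccc(C(=O)O)cc1O[Si](C)(C)C(C)(C)C | intermediate
21 | 3-(tert-butyldimethylsilyloxy)-4-methoxybenzoyl chloride | COc1ccc(C(=O)Cl)cc1O[Si](C)(C)C(C)(C)C | intermediate
22 | silyl-protected target ester | COc1ccc(C(=O)O[C@@H]2C[C@](C)(O)C[C@H]3[C@@H](C[C@@]4(C)O[C@@H]34)[C@@H]2C(C)C)cc1O[Si](C)(C)C(C)(C)C | intermediate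
23 | CNP0106636.1 | COc1ccc(C(=O)O[C@@H]2C[C@](C)(O)C[C@H]3[C@@H](C[C@@]4(C)O[C@@H]34)[C@@H]2C(C)C)cc1O | target

**Step count and risks**

Total steps: 16. Longest linear sequence: 15 steps (steps 1–13, 15 and 16, from 1 to 23).

Steps most likely to fail:

1. Step 9. The closure may run through the other ring conformer, with isopropyl gauche to the forming bond, and so lose facial selectivity at the aldehyde. Fallback, setting out from 12 and returning at 13: the cyclisation is run without regard to the carbinol configuration, giving the C7-epimeric alcohol F1 alone or mixed with 13. This is oxidised with Dess–Martin periodinane and NaHCO3, without base so that the exocyclic alkene stays out of conjugation and C8 is not touched, to the β,γ-unsaturated ketone F2. Reduction with LiBH(s-Bu)3 in THF at −78 °C should then deliver hydride from the equatorial side, anti to the neighbouring isopropyl group, to give the pseudo-axial alcohol 13. The stereocentre is then set by reagent approach to a ketone and no longer by the ene transition state.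

2. Step 3. Exo selectivity at the isopropyl-bearing radical carbon may be incomplete. Fallback, setting out from 6 (as an exo/endo mixture) and returning at 6: the ketone is masked with ethylene glycol and PPTS in benzene to give the dioxolane lactone F3 as the mixture. With the β-elimination pathway closed, the lactone α-carbon is equilibrated with catalytic t-BuOK in t-BuOH to the thermodynamically preferred exo dioxolane lactone F4. Aqueous HCl in acetone returns 6 as the exo isomer. Control is thermodynamic here, not kinetic.

3. Step 13. Facial selectivity on the cyclopentene may be poor if the bishomoallylic hydroxyl is too remote to direct. Fallback, setting out from 16 and returning at 17: Shi epoxidation with the fructose-derived ketone catalyst of the enantiomeric series matched to the H-8a face, KHSO5 (as 2KHSO5·KHSO4·K2SO4), K2CO3, MeCN/dimethoxymethane/H2O, 0 °C. The face is then chosen by the catalyst and not by the substrate hydroxyl; it makes no new compound (F0).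

Further compounds
F1 | step 9 | 7-epi-13, 7-hydroxy-8-isopropyl-5-methylene-1,3a,4,5,6,7,8,8a-octahydroazulen-2-yl triflate with 7-OH trans to isopropyl | O[C@H]1CC(=C)C[C@H]2[C@@H](CC(OS(=O)(=O)C(F)(F)F)=C2)[C@@H]1C(C)C
F2 | step 9 | 8-isopropyl-5-methylene-7-oxo-1,3a,4,5,6,7,8,8a-octahydroazulen-2-yl triflate | O=C1CC(=C)C[C@H]2[C@@H](CC(OS(=O)(=O)C(F)(F)F)=C2)[C@@H]1C(C)C
F3 | step 3 | ethylene ketal of keto lactone 6, mixture at the isopropyl-bearing carbon | O=C1O[C@H]2CC3(OCCO3)C[C@H]2C1C(C)C
F4 | step 3 | ethylene ketal of keto lactone 6, isopropyl exo | O=C1O[C@H]2CC3(OCCO3)C[C@H]2[C@@H]1C(C)C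
F0 | step 13 | none | none
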